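**Retrosynthetic overview**

1. Final C–C bond: the ketone carbon is bonded to the methyl-bearing alkene carbon of the pyranone half in one Pd-catalysed three-component carbonylative Stille coupling (alkenyl iodide of the sec-butyl half + CO + alkenylstannane of the pyranone half); dilute acid then frees the pyranone OH.
2. Enabling feature: the acyclic cross-conjugated C=C–C(=O)–C=C unit, a carbonyl carbon bonded only to two sp2 carbons, each the CH3-bearing end of an (E)-trisubstituted alkene. CO can therefore be the carbonyl, and both alkenes come from methyl alkynes by syn-hydrometalation; the 2H-pyran-2-one ring and the doubly allylic CH(CH3) centre only need neutral conditions.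
3. Stannane ⇐ methyl alkyne (Pd hydrostannation) ⇐ vinylogous aldol/dehydration of 6-ethyl-4-(methoxymethoxy)-3,5-dimethylpyran-2-one with (2E,4S)-2,4-dimethylhept-2-en-5-ynal.
4. Ynenal and its CH(CH3) centre ⇐ (S)-pent-3-yn-2-yl mesylate + 3-ethoxymethacrolein (Marshall propargylation, acid transposition); iodide ⇐ (S)-2-methylbutan-1-ol (Corey–Fuchs/MeI, hydrozirconation–iodination).
5. Ring order: the only ring, the 2H-pyran-2-one, is closed first (step 6, lactonisation of a 3,5-diketo ester); nothing is cyclised afterwards.

Key step: step 14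

Remark on the chemistry: the pyranone 4-OH is carried as its methoxymethyl ether from step 7 to step 15, because a free vinylogous acid would be O-acylated by the acylpalladium intermediate of step 14 and would consume base in step 11.

**Route**

Step 1
Reactants: 1 (S)-2-methylbutan-1-ol
Product: 2 (S)-2-methylbutanal
Conditions: TEMPO (1 mol %), KBr (10 mol %), aq. NaOCl (pH 9), CH2Cl2, 0 °C
Reagents that add atoms: none
Why: Anelli oxidation (TEMPO-catalysed hypochlorite oxidation) stops at the aldehyde under buffered biphasic conditions at 0 °C and should leave the α-stereocentre, carried over from 1, intact.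

Step 2
Reactants: 2 (S)-2-methylbutanal
Product: 3 (S)-1,1-dibromo-3-methylpent-1-ene
Conditions: CBr4 (2 equiv), PPh3 (4 equiv), CH2Cl2, 0 °C
Reagents that add atoms: carbon tetrabromide, BrC(Br)(Br)Br
Why: First stage of the Corey–Fuchs sequence (dibromomethylene Wittig reaction), which is fast and non-basic at 0 °C, so the enolisable α-centre should not epimerise.

Step 3
Reactants: 3 (S)-1,1-dibromo-3-methylpent-1-ene
Product: 5 (S)-4-methylhex-2-yne, via lithium acetylide 4 (not isolated)
Conditions: n-BuLi (2.1 equiv), THF, −78 °C; then MeI, −78 °C → rt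
Reagents that add atoms: iodomethane, CI
Why: Second stage of the Corey–Fuchs sequence: Br/Li exchange and Fritsch–Buttenberg–Wiechell rearrangement give the lithium acetylide, which is C-methylated by MeI, while the propargylic C–H is not acidic enough to be touched.

Step 4
Reactants: 5 (S)-4-methylhex-2-yne
Product: 7 (2E,4S)-2-iodo-4-methylhex-2-ene, via alkenylzirconocene chloride 6 (not isolated)
Conditions: Cp2Zr(H)Cl (1.5 equiv), THF, 50 °C; then I2, 0 °C
Reagents that add atoms: iodine, II
Why: Hydrozirconation with Schwartz's reagent is a syn addition that, after equilibration with a slight excess of hydride, should place Zr on the methyl-bearing carbon away from the sec-butyl branch, and iodinolysis of the C–Zr bond proceeds with retention to the (E)-iodide.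

Step 5
Reactants: 8 methyl 2-methyl-3-oxopentanoate; 9 N-methoxy-N-methylpropanamide
Product: 11 methyl 2,4-dimethyl-3,5-dioxoheptanoate, via keto ester dianion 10 (not isolated)
Conditions: NaH, THF, 0 °C; n-BuLi, 0 °C; then 9, −78 → 0 °C; aq. HCl
Reagents that add atoms: none
Why: γ-Acylation of a β-keto ester dianion, in which the more reactive γ-carbanion attacks the Weinreb amide and the stable tetrahedral adduct prevents over-addition.

Step 6
Reactants: 11 methyl 2,4-dimethyl-3,5-dioxoheptanoate
Product: 12 6-ethyl-4-hydroxy-3,5-dimethyl-2H-pyran-2-one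
Conditions: DBU (1.5 equiv), toluene, 80 °C; aq. HCl
Reagents that add atoms: none
Why: Base-mediated enolisation and lactonisation of a 3,5-diketo ester (enol oxygen onto the methyl ester, loss of MeOH) is the standard 4-hydroxy-2-pyranone synthesis and is driven by formation of the conjugated pyranone.

Step 7
Reactants: 12 6-ethyl-4-hydroxy-3,5-dimethyl-2H-pyran-2-one
Product: 13 6-ethyl-4-(methoxymethoxy)-3,5-dimethyl-2H-pyran-2-one
Conditions: MOMCl, i-Pr2NEt, CH2Cl2, 0 °C → rt
Reagents that add atoms: chloromethyl methyl ether, COCCl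
Why: O-Alkylation of the pyranonate anion of a vinylogous acid with MOMCl should give the 4-O-MOM ether, a vinylogous acetal ester that is stable to base and Pd(0) and removable with dilute acid.

Step 8
Reactants: 14 pent-3-yn-2-one
Product: 15 (S)-pent-3-yn-2-ol
Conditions: Ru[(S,S)-TsDPEN](p-cymene) (0.5 mol %), i-PrOH, rt
Reagents that add atoms: none
Why: Noyori asymmetric transfer hydrogenation of an α,β-acetylenic ketone, in which the (S,S)-diamine ligand directs hydride to one carbonyl face through the six-membered metal–ligand bifunctional transition state and should give the (S)-propargylic alcohol in high enantiomeric purity.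

Step 9
Reactants: 15 (S)-pent-3-yn-2-ol
Product: 16 (S)-pent-3-yn-2-yl methanesulfonate
Conditions: MsCl, Et3N, CH2Cl2, −78 → 0 °C
Reagents that add atoms: methanesulfonyl chloride, CS(=O)(=O)Cl
Why: Sulfonylation at oxygen does not break the C–O bond, so the configuration is retained.

Step 10
Reactants: 16 (S)-pent-3-yn-2-yl methanesulfonate; 17 (E)-3-ethoxy-2-methylprop-2-enal
Product: 20 (2E,4S)-2,4-dimethylhept-2-en-5-ynal, via allenylzinc reagent 18 (not isolated), via hydroxy enol ether 19 (not isolated)
Conditions: Pd(OAc)2 (5 mol %), PPh3 (5 mol %), Et2Zn (3 equiv), THF, −78 → −20 °C; then 1 M aq. HCl, 0 °C → rt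
Reagents that add atoms: water, O
Why: Marshall propargylation, in which anti SN2′ attack of Pd(0) on the mesylate, Pd-to-Zn exchange and cyclic SE2′ addition of the allenylzinc to the aldehyde set the CH(CH3) centre with net inversion at the former C–OMs carbon, after which aqueous acid ionises the γ-ethoxy allylic alcohol and hydrolyses it with 1,3-transposition to the (E)-2-methyl-2-enal (the established use of 3-ethoxymethacrolein as a 2-methylpropenal building block), erasing the uncontrolled carbinol centre.

Step 11
Reactants: 13 6-ethyl-4-(methoxymethoxy)-3,5-dimethyl-2H-pyran-2-one; 20 (2E,4S)-2,4-dimethylhept-2-en-5-ynal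
Product: 22 6-[(4E,6S)-3-hydroxy-4,6-dimethylnon-4-en-7-yn-2-yl]-4-(methoxymethoxy)-3,5-dimethyl-2H-pyran-2-one (mixture of epimers at the two new centres), via lithiated pyranone 21 (not isolated)
Conditions: LDA (1.05 equiv), THF, −78 °C; then 20, −78 °C; aq. NH4Cl
Reagents that add atoms: none
Why: Vinylogous aldol addition, in which LDA removes a proton from the CH2 of the 6-ethyl group (the only alkyl position conjugated through both ring C=C bonds to the lactone C=O) and the extended enolate adds 1,2 to the enal faster than it deprotonates it; the two new centres are not controlled and are removed in step 12.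

Step 12
Reactants: 22 aldol adduct
Product: 24 6-[(2E,4E,6S)-4,6-dimethylnona-2,4-dien-7-yn-2-yl]-4-(methoxymethoxy)-3,5-dimethyl-2H-pyran-2-one, via allylic mesylate 23 (not isolated)
Conditions: MsCl, Et3N, CH2Cl2, 0 °C; then DBU, 0 °C → rt
Reagents that add atoms: none
Why: Mesylation followed by DBU-induced E2/E1cB elimination removes the acidified proton next to the pyranone and should give the conjugated, thermodynamically preferred (E)-trisubstituted alkene, DBU being too weak a base to deprotonate the doubly allylic CH(CH3) centre.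

Step 13
Reactants: 24 methyl alkyne
Product: 25 4-(methoxymethoxy)-3,5-dimethyl-6-[(2E,4E,6S,7E)-4,6-dimethyl-8-(tributylstannyl)nona-2,4,7-trien-2-yl]-2H-pyran-2-one
Conditions: Bu3SnH (1.2 equiv, slow addition), PdCl2(PPh3)2 (3 mol %), THF, 0 °C
Reagents that add atoms: tributyltin hydride, CCCC[SnH](CCCC)CCCC
Why: Pd-catalysed hydrostannation is a syn addition of Sn–H that, on an alkyne flanked by a branched sp3 carbon and a methyl group, should deliver tin to the methyl-bearing carbon and give the (E)-alkenylstannane, the alkyne reacting much faster than the trisubstituted alkenes or the pyranone.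

Step 14
Reactants: 7 (2E,4S)-2-iodo-4-methylhex-2-ene; 25 alkenylstannane; 26 carbon monoxide
Product: 28 4-(methoxymethoxy)-3,5-dimethyl-6-[(2E,4E,6S,7E,10E,12S)-4,6,8,10,12-pentamethyl-9-oxotetradeca-2,4,7,10-tetraen-2-yl]-2H-pyran-2-one, via acylpalladium iodide 27 (not isolated)
Conditions: Pd2(dba)3 (5 mol %), AsPh3 (40 mol %), CO (3 atm), NMP, 45 °C
Reagents that add atoms: none
Why: Pd(0) inserts into the C–I bond of 7 with retention, CO inserts to give the α,β-unsaturated acylpalladium iodide 27, the alkenyl group of 25 is transferred from tin to palladium with retention, and reductive elimination forms the bond between the carbonyl carbon and the methyl-bearing alkenyl carbon of the pyranone half. The closest known reaction type is the Stille carbonylative cross-coupling of alkenyl iodides with alkenylstannanes, the standard entry to unsymmetrical divinyl ketones. No ring is closed and no stereocentre is created; both existing centres are remote from the metal and the medium is neutral, so the doubly allylic CH(CH3) centre should neither epimerise nor move into conjugation. The step needs carbonylative rather than direct coupling, which the CO pressure and the slow transmetalation of the α-methyl-substituted stannane secure, because CO insertion into the alkenyl–Pd bond is much faster than tin-to-palladium transfer. It also needs retention of both (E)-alkene geometries, which is inherent to oxidative addition, insertion and transmetalation at sp2 carbon, and C- rather than O-acylation, which the MOM ether on the pyranone oxygen secures. In one operation three components give the whole carbon skeleton and the cross-conjugated dienone from two halves that each come from a methyl alkyne.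

Step 15
Reactants: 28 MOM-protected dienone
Product: 29 4-hydroxy-3,5-dimethyl-6-[(2E,4E,6S,7E,10E,12S)-4,6,8,10,12-pentamethyl-9-oxotetradeca-2,4,7,10-tetraen-2-yl]-2H-pyran-2-one
Conditions: 1 M aq. HCl, THF, rt
Reagents that add atoms: none
Why: Acid hydrolysis of the methoxymethyl ether of a vinylogous acid (an acetal ester) should be fast under dilute aqueous acid, conditions too mild to trigger Nazarov cyclisation of the dienone or to disturb the skipped diene and the two stereocentres.

**Compound list**

1 | (S)-2-methylbutan-1-ol | CC[C@H](C)CO | starting material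
2 | (S)-2-methylbutanal | CC[C@H](C)C=O | intermediate
3 | (S)-1,1-dibromo-3-methylpent-1-ene | CC[C@H](C)C=C(Br)Br | intermediate
4 | lithium (S)-3-methylpent-1-yn-1-ide (formed in situ) | CC[C@H](C)C#C[Li] | intermediate
5 | (S)-4-methylhex-2-yne | CC[C@H](C)C#CC | intermediate
6 | chlorobis(cyclopentadienyl)[(2E,4S)-4-methylhex-2-en-2-yl]zirconium (formed in situ) | CC[C@H](C)/C=C(\C)[Zr](Cl)(C1C=CC=C1)C1C=CC=C1 | intermediate
7 | (2E,4S)-2-iodo-4-methylhex-2-ene | CC[C@H](C)/C=C(\C)I | intermediate
8 | methyl 2-methyl-3-oxopentanoate (racemic) | CCC(=O)C(C)C(=O)OC | starting material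
9 | N-methoxy-N-methylpropanamide | CCC(=O)N(C)OC | starting material
10 | sodium lithium C2,C4-dianion of methyl 2-methyl-3-oxopentanoate (formed in situ) | C[CH-]C(=O)[C-](C)C(=O)OC.[Na+].[Li+] | intermediate
11 | methyl 2,4-dimethyl-3,5-dioxoheptanoate (stereoisomer/tautomer mixture) | CCC(=O)C(C)C(=O)C(C)C(=O)OC | intermediate
12 | 6-ethyl-4-hydroxy-3,5-dimethyl-2H-pyran-2-one | CCc1oc(=O)c(C)c(O)c1C | intermediate
13 | 6-ethyl-4-(methoxymethoxy)-3,5-dimethyl-2H-pyran-2-one | CCc1oc(=O)c(C)c(OCOC)c1C | intermediate
14 | pent-3-yn-2-one | CC#CC(C)=O | starting material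
15 | (S)-pent-3-yn-2-ol | CC#C[C@H](C)O | intermediate
16 | (S)-pent-3-yn-2-yl methanesulfonate | CC#C[C@H](C)OS(C)(=O)=O | intermediate
17 | (E)-3-ethoxy-2-methylprop-2-enal (3-ethoxymethacrolein) | CCO/C=C(C)/C=O | starting material
18 | ethyl[(aR)-penta-2,3-dien-2-yl]zinc (formed in situ) | CC[Zn]C(C)=[C@@]=C(C)[H] | intermediate
19 | (1E,4R)-1-ethoxy-2,4-dimethylhept-1-en-5-yn-3-ol (C3 epimers, mainly anti; formed in situ) | CC#C[C@@H](C)C(O)/C(C)=C/OCC | intermediate
20 | (2E,4S)-2,4-dimethylhept-2-en-5-ynal | CC#C[C@@H](C)/C=C(\C)C=O | intermediate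
21 | 6-(1-lithioethyl)-4-(methoxymethoxy)-3,5-dimethyl-2H-pyran-2-one, extended enolate (formed in situ) | C[CH-]c1oc(=O)c(C)c(OCOC)c1C.[Li+] | intermediate
22 | 6-[(4E,6S)-3-hydroxy-4,6-dimethylnon-4-en-7-yn-2-yl]-4-(methoxymethoxy)-3,5-dimethyl-2H-pyran-2-one (epimers at C2 and C3 of the side chain) | CC#C[C@@H](C)/C=C(\C)C(O)C(C)c1oc(=O)c(C)c(OCOC)c1C | intermediate
23 | (4E,6S)-2-[4-(methoxymethoxy)-3,5-dimethyl-2-oxo-2H-pyran-6-yl]-4,6-dimethylnon-4-en-7-yn-3-yl methanesulfonate (formed in situ) | CC#C[C@@H](C)/C=C(\C)C(OS(C)(=O)=O)C(C)c1oc(=O)c(C)c(OCOC)c1C | intermediate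
24 | 6-[(2E,4E,6S)-4,6-dimethylnona-2,4-dien-7-yn-2-yl]-4-(methoxymethoxy)-3,5-dimethyl-2H-pyran-2-one | CC#C[C@@H](C)/C=C(C)/C=C(\C)c1oc(=O)c(C)c(OCOC)c1C | intermediate
25 | 4-(methoxymethoxy)-3,5-dimethyl-6-[(2E,4E,6S,7E)-4,6-dimethyl-8-(tributylstannyl)nona-2,4,7-trien-2-yl]-2H-pyran-2-one | CCCC[Sn](CCCC)(CCCC)/C(C)=C/[C@@H](C)/C=C(C)/C=C(\C)c1oc(=O)c(C)c(OCOC)c1C | intermediate
26 | carbon monoxide | [C-]#[O+] | starting material
27 | trans-iodo[(2E,4S)-2,4-dimethylhex-2-enoyl]bis(triphenylarsine)palladium(II) (formed in situ) | CC[C@H](C)/C=C(\C)C(=O)[Pd](I)([As](c1ccccc1)(c1ccccc1)c1ccccc1)[As](c1ccccc1)(c1ccccc1)c1ccccc1 | intermediate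
28 | 4-(methoxymethoxy)-3,5-dimethyl-6-[(2E,4E,6S,7E,10E,12S)-4,6,8,10,12-pentamethyl-9-oxotetradeca-2,4,7,10-tetraen-2-yl]-2H-pyran-2-one | CC[C@H](C)/C=C(\C)C(=O)/C(C)=C/[C@@H](C)/C=C(C)/C=C(\C)c1oc(=O)c(C)c(OCOC)c1C | intermediate
29 | 4-hydroxy-3,5-dimethyl-6-[(2E,4E,6S,7E,10E,12S)-4,6,8,10,12-pentamethyl-9-oxotetradeca-2,4,7,10-tetraen-2-yl]-2H-pyran-2-one | CC[C@H](C)/C=C(\C)C(=O)/C(C)=C/[C@@H](C)/C=C(C)/C=C(\C)c1oc(=O)c(C)c(O)c1C | target

**Step count**

Total steps: 15. Longest linear sequence: 8 steps (14 → 29 through steps 8–15; the pyranone branch 8 → 29 through steps 5–7 and 11–15 is equally long).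

**Three steps most likely to fail**

Step 14 (carbonylative coupling). Tin-to-palladium transfer from the α-methyl-substituted alkenylstannane may be slower than decay of the acylpalladium species, so that homocoupling, protodestannylation or CO-free direct coupling takes over. The fallback sets out from 7 and 25 and comes back at 28; it preforms the acyl half and couples it without CO under copper mediation. Iodide 7 undergoes iodine–lithium exchange (t-BuLi, Et2O, −78 °C) to (4S)-4-methylhex-2-en-2-yllithium F1 (lithium trans to the sec-butyl group), which is carboxylated with CO2 to (2E,4S)-2,4-dimethylhex-2-enoic acid F2. Esterification with thiophenol (DCC, DMAP, CH2Cl2) gives S-phenyl (2E,4S)-2,4-dimethylhex-2-enethioate F3. Liebeskind–Srogl coupling of F3 with stannane 25 (Pd2(dba)3, tri(2-furyl)phosphine, copper(I) diphenylphosphinate, THF, rt) should give 28 under neutral conditions, the copper carboxylate activating both the thioester and the hindered stannane.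

Step 10 (propargylation/transposition). The aldehyde of 17 is deactivated by its β-ethoxy group, so capture of the allenylzinc may be slow enough for the reagent to racemise or be protonated, lowering conversion and enantiomeric purity. The fallback sets out from 16 and comes back at 20; it uses a fully reactive aldehyde and unveils the enal by a separate allylic transposition. The same allenylzinc 18 (Pd(OAc)2, PPh3, Et2Zn, THF, −20 °C) is added to methacrolein to give (4R)-2,4-dimethylhept-1-en-5-yn-3-ol F4 (C3 epimers). PBr3 (Et2O, −10 °C) converts F4 with allylic rearrangement into the primary bromide (2E,4S)-1-bromo-2,4-dimethylhept-2-en-5-yne F5. N-Oxide oxidation of F5 (N-methylmorpholine N-oxide, MeCN, rt) should give enal 20.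

Step 13 (hydrostannation). Regiocontrol of Sn–H addition across the internal alkyne may be incomplete (tin partly delivered to the carbon next to the stereocentre), and separation of the regioisomeric stannanes may be poor. The fallback sets out from 24 and comes back at 25; it fixes the regiochemistry by thermodynamically controlled hydrozirconation. Alkyne 24 is treated with Cp2Zr(H)Cl (THF, 0 °C → rt) to give the alkenylzirconocene chloride of 24 F6, with zirconium on the methyl-bearing carbon, which is iodinated (I2, 0 °C) to 6-[(2E,4E,6S,7E)-8-iodo-4,6-dimethylnona-2,4,7-trien-2-yl]-4-(methoxymethoxy)-3,5-dimethyl-2H-pyran-2-one F7. Pd-catalysed stannylation of F7 with hexabutylditin (PdCl2(PPh3)2, THF, 50 °C) should return stannane 25.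

**Further compounds**

F1 | step 14 | (4S)-4-methylhex-2-en-2-yllithium (Li trans to the sec-butyl group; formed in situ) | CC[C@H](C)/C=C(\C)[Li]
F2 | step 14 | (2E,4S)-2,4-dimethylhex-2-enoic acid | CC[C@H](C)/C=C(\C)C(=O)O
F3 | step 14 | S-phenyl (2E,4S)-2,4-dimethylhex-2-enethioate | CC[C@H](C)/C=C(\C)C(=O)Sc1ccccc1
F4 | step 10 | (4R)-2,4-dimethylhept-1-en-5-yn-3-ol (C3 epimers) | CC#C[C@@H](C)C(O)C(C)=C
F5 | step 10 | (2E,4S)-1-bromo-2,4-dimethylhept-2-en-5-yne | CC#C[C@@H](C)/C=C(\C)CBr
F6 | step 13 | chlorobis(cyclopentadienyl){(2E,4S,5E,7E)-8-[4-(methoxymethoxy)-3,5-dimethyl-2-oxo-2H-pyran-6-yl]-4,6-dimethylnona-2,5,7-trien-2-yl}zirconium (formed in situ) | Cl[Zr](C1C=CC=C1)(C1C=CC=C1)/C(C)=C/[C@@H](C)/C=C(C)/C=C(\C)c1oc(=O)c(C)c(OCOC)c1C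
F7 | step 13 | 6-[(2E,4E,6S,7E)-8-iodo-4,6-dimethylnona-2,4,7-trien-2-yl]-4-(methoxymethoxy)-3,5-dimethyl-2H-pyran-2-one | I/C(C)=C/[C@@H](C)/C=C(C)/C=C(\C)c1oc(=O)c(C)c(OCOC)c1C
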